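**Plan**

- Hydroazulene numbering is used (C1–C3, C3a, C4–C8, C8a). The retrosynthesis cuts the ester C–O, then C6=C7 (ring-closing metathesis), then C7–C8 and C4–C5 (vinyl and 2-methylallyl additions to two aldehydes), and last C1–C8a together with C3–C3a.
- The last cut is possible because, in the five-membered ring, the tertiary carbinol C3 lies β to the oxygen-bearing C4 across C3a (an aldol retron), and the quaternary C8a is the β-carbon of the same C4 carbonyl. C4–C3a–C8a is therefore an enal, and C1–C2–C3(OH)(iPr) is a ring-opened 1-isopropylcyclopropanol.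
- Forward: the E-enal (C8 carried as an acetal) and the cyclopropanol are joined in one photo-organocatalytic operation to the fully substituted cyclopentane. C4 is then allylated, C8 is unmasked and vinylated, the seven-membered ring is closed by metathesis, C8 is oxidised and the C4 hydroxyl is acylated.
- Stereochemistry: C8a, C3a and C3 come from the chiral amine and the E geometry of the enal in the key step; C4 comes from chelation-controlled allylation. The trans ring fusion is the trans relation of the formyl and acetal groups on the cyclopentane.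

Key step: step 5

Remark on the chemistry: the carbinol carbon made in step 8 (C8) forms as both epimers and becomes the ketone in step 10, so 12 and 13 carry no descriptor there; 1, 5 and 15 are taken as commercial.

**Step 1**
Reactants: 1 ethyl (2E)-3-methyl-4-oxobut-2-enoate
Product: 2 ethyl (2E)-4,4-dimethoxy-3-methylbut-2-enoate
Conditions: HC(OMe)3, MeOH, p-TsOH·H2O (cat.), rt
Reagents that add atoms: trimethyl orthoformate, COC(OC)OC; methanol, CO
Why: Acid-catalysed acetalisation with an orthoester as water scavenger is selective for the aldehyde, masks the future C8 carbonyl carbon and should leave the E double bond untouched.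

**Step 2**
Reactants: 2 ethyl (2E)-4,4-dimethoxy-3-methylbut-2-enoate
Product: 3 (2E)-4,4-dimethoxy-3-methylbut-2-en-1-ol
Conditions: iBu2AlH (2.2 equiv), CH2Cl2, −78 °C; aqueous work-up
Reagents that add atoms: none
Why: 1,2-Reduction of an α,β-unsaturated ester by diisobutylaluminium hydride at low temperature gives the allylic alcohol without touching the acetal or the alkene geometry.

**Step 3**
Reactants: 3 (2E)-4,4-dimethoxy-3-methylbut-2-en-1-ol
Product: 4 (2E)-4,4-dimethoxy-3-methylbut-2-enal
Conditions: MnO2 (excess), CH2Cl2, rt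
Reagents that add atoms: none
Why: Allylic oxidation with MnO2 stops at the enal and keeps the E geometry that later encodes the trans relation of the two ring-fusion appendages.

**Step 4**
Reactants: 5 methyl 2-methylpropanoate
Product: 6 1-(propan-2-yl)cyclopropan-1-ol
Conditions: EtMgBr (2.4 equiv), Ti(OiPr)4 (0.2 equiv), Et2O, 0 °C → rt; aq. NH4Cl
Reagents that add atoms: ethylmagnesium bromide, CC[Mg]Br
Why: Kulinkovich cyclopropanation, in which the titanacyclopropane formed from EtMgBr and Ti(OiPr)4 adds twice to the ester carbonyl to give the 1-substituted cyclopropanol.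

**Step 5**
Reactants: 4 (2E)-4,4-dimethoxy-3-methylbut-2-enal; 6 1-(propan-2-yl)cyclopropan-1-ol
Product: 9 (1R,2R,5S)-5-(dimethoxymethyl)-2-hydroxy-5-methyl-2-(propan-2-yl)cyclopentane-1-carbaldehyde, via iminium trifluoroacetate 7 (not isolated), via open-chain enamine 8 (not isolated)
Conditions: (S)-2-{bis[3,5-bis(trifluoromethyl)phenyl](trimethylsilyloxy)methyl}-4,4-difluoropyrrolidine (20 mol%), CF3CO2H (40 mol%), 6 in twofold excess, MeCN, 365 nm LED, 25 °C, argon; aqueous work-up
Reagents that add atoms: none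
Why: Proposed new method: 4 condenses with the amine and CF3CO2H to iminium ion 7; its near-UV excited state oxidises 6 by single-electron transfer, the cyclopropanol radical cation opens to the primary β-keto radical •CH2CH2C(=O)iPr, and this radical couples with the 5π β-enaminyl radical at the fully substituted β-carbon to give enamine 8 with release of CF3CO2H, after which 8 adds to the tethered isopropyl ketone and hydrolysis frees 9 and returns the amine (redox-neutral overall). The closest known reaction type is the photochemical iminium/enamine organocascade of cyclopropanols with β-aryl enals to cyclopentanols; new here are the aliphatic β,β-disubstituted enal (hence 365 nm light) and the quaternary centre, which is reached by radical–radical coupling and so escapes the steric limits of a polar conjugate addition. The only ring closed is the cyclopentane, by a 5-(enolexo)-exo-trig aldol addition. The diarylsilyloxymethyl group of the S amine shields one face of the E iminium ion and of enamine 8, so both new bonds form on the open face: this sets the quaternary carbon (5S) and, because the acetal is trans to the formyl carbon in 4, places the formyl group cis to the ring methyl and trans to the acetal (1R); in the aldol the isopropyl group turns away from the iminium carbon, so hydroxyl and formyl end up cis (2R), which should also be the most stable arrangement (hydrogen bond, large groups trans to the formyl group). The step needs β-coupling, the enamine as the only aldol donor and retention of the E geometry: the spin density of the enaminyl radical gives the first, the fact that only the aldehyde forms an enamine gives the second, and a geometry leak would give a separable diastereomer, not the enantiomer.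

**Step 6**
Reactants: 9 (1R,2R,5S)-5-(dimethoxymethyl)-2-hydroxy-5-methyl-2-(propan-2-yl)cyclopentane-1-carbaldehyde
Product: 10 (1R,2S,3S)-3-(dimethoxymethyl)-2-[(1S)-1-hydroxy-3-methylbut-3-en-1-yl]-3-methyl-1-(propan-2-yl)cyclopentan-1-ol
Conditions: 3-bromo-2-methylprop-1-ene (2 equiv), In powder (1.5 equiv), THF/H2O (1:1), rt
Reagents that add atoms: 3-bromo-2-methylprop-1-ene, CC(=C)CBr
Why: Indium-mediated Barbier allylation in water, in which the free tertiary hydroxyl and the aldehyde oxygen chelate the metal so that the allyl group attacks the six-membered chelate on the face remote from the quaternary ring carbon, which should set the new carbinol centre as S.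

**Step 7**
Reactants: 10 (1R,2S,3S)-3-(dimethoxymethyl)-2-[(1S)-1-hydroxy-3-methylbut-3-en-1-yl]-3-methyl-1-(propan-2-yl)cyclopentan-1-ol
Product: 11 (1S,2S,3R)-3-hydroxy-2-[(1S)-1-hydroxy-3-methylbut-3-en-1-yl]-1-methyl-3-(propan-2-yl)cyclopentane-1-carbaldehyde
Conditions: p-TsOH·H2O (0.1 equiv), acetone/H2O (10:1), rt
Reagents that add atoms: water, O
Why: Mild acid-catalysed acetal hydrolysis frees the neopentyl aldehyde, which cannot epimerise (quaternary α-carbon) and should not close a lactol because the hydroxyl-bearing arm is trans to it on the cyclopentane.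

**Step 8**
Reactants: 11 (1S,2S,3R)-3-hydroxy-2-[(1S)-1-hydroxy-3-methylbut-3-en-1-yl]-1-methyl-3-(propan-2-yl)cyclopentane-1-carbaldehyde
Product: 12 (1R,2S,3S)-2-[(1S)-1-hydroxy-3-methylbut-3-en-1-yl]-3-(1-hydroxyprop-2-en-1-yl)-3-methyl-1-(propan-2-yl)cyclopentan-1-ol (both epimers at the new carbinol carbon)
Conditions: vinylmagnesium bromide (4 equiv), THF, −78 → 0 °C; aq. NH4Cl
Reagents that add atoms: vinylmagnesium bromide, C=C[Mg]Br
Why: Grignard 1,2-addition to a non-enolisable aldehyde, in which the new carbinol centre forms as a mixture of epimers that is erased by the oxidation in step 10.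

**Step 9**
Reactants: 12 (1R,2S,3S)-2-[(1S)-1-hydroxy-3-methylbut-3-en-1-yl]-3-(1-hydroxyprop-2-en-1-yl)-3-methyl-1-(propan-2-yl)cyclopentan-1-ol
Product: 13 (3R,3aS,4S,8aS)-6,8a-dimethyl-3-(propan-2-yl)-1,2,3,3a,4,5,8,8a-octahydroazulene-3,4,8-triol (both C8 epimers)
Conditions: second-generation Grubbs catalyst, (H2IMes)(PCy3)Cl2Ru=CHPh (5 mol%), CH2Cl2 (2 mM), 40 °C
Reagents that add atoms: none
Why: Ring-closing olefin metathesis between the vinyl carbinol and the 1,1-disubstituted alkene should form the trisubstituted C6=C7 bond and the seven-membered ring, with loss of ethene as driving force and the trans ring fusion fixed by the two trans appendages.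

**Step 10**
Reactants: 13 (3R,3aS,4S,8aS)-6,8a-dimethyl-3-(propan-2-yl)-1,2,3,3a,4,5,8,8a-octahydroazulene-3,4,8-triol
Product: 14 (3R,3aS,4S,8aS)-3,4-dihydroxy-6,8a-dimethyl-3-(propan-2-yl)-2,3,3a,4,5,8a-hexahydroazulen-8(1H)-one
Conditions: MnO2 (20 equiv), CH2Cl2, rt
Reagents that add atoms: none
Why: MnO2 oxidises only the allylic alcohol, so both epimers should converge on the enone while the homoallylic secondary and the tertiary hydroxyl groups stay.

**Step 11**
Reactants: 14 (3R,3aS,4S,8aS)-3,4-dihydroxy-6,8a-dimethyl-3-(propan-2-yl)-2,3,3a,4,5,8a-hexahydroazulen-8(1H)-one; 15 3,4,5-trimethoxybenzoyl chloride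
Product: 16 (3R,3aS,4S,8aS)-3-hydroxy-6,8a-dimethyl-8-oxo-3-(propan-2-yl)-1,2,3,3a,4,5,8,8a-octahydroazulen-4-yl 3,4,5-trimethoxybenzoate
Conditions: Et3N (2 equiv), DMAP (0.2 equiv), CH2Cl2, 0 °C → rt
Reagents that add atoms: none
Why: DMAP-catalysed acyl transfer from the acid chloride is selective for the secondary hydroxyl over the hindered tertiary one and touches no stereocentre.

**Compound list**

1 | ethyl (2E)-3-methyl-4-oxobut-2-enoate | CCOC(=O)/C=C(\C)C=O | starting material
2 | ethyl (2E)-4,4-dimethoxy-3-methylbut-2-enoate | CCOC(=O)/C=C(\C)C(OC)OC | intermediate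
3 | (2E)-4,4-dimethoxy-3-methylbut-2-en-1-ol | OC/C=C(\C)C(OC)OC | intermediate
4 | (2E)-4,4-dimethoxy-3-methylbut-2-enal | O=C/C=C(\C)C(OC)OC | intermediate
5 | methyl 2-methylpropanoate | COC(=O)C(C)C | starting material
6 | 1-(propan-2-yl)cyclopropan-1-ol | CC(C)C1(O)CC1 | intermediate
7 | (2S)-2-{bis[3,5-bis(trifluoromethyl)phenyl](trimethylsilyloxy)methyl}-1-[(2E)-4,4-dimethoxy-3-methylbut-2-en-1-ylidene]-4,4-difluoropyrrolidin-1-ium trifluoroacetate (not isolated) | COC(OC)/C(C)=C/C=[N+]1CC(F)(F)C[C@H]1C(O[Si](C)(C)C)(c1cc(cc(c1)C(F)(F)F)C(F)(F)F)c1cc(cc(c1)C(F)(F)F)C(F)(F)F.[O-]C(=O)C(F)(F)F | intermediate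
8 | (6S,7E)-8-[(2S)-2-{bis[3,5-bis(trifluoromethyl)phenyl](trimethylsilyloxy)methyl}-4,4-difluoropyrrolidin-1-yl]-6-(dimethoxymethyl)-2,6-dimethyloct-7-en-3-one (not isolated) | CC(C)C(=O)CC[C@](C)(C(OC)OC)/C=C/N1CC(F)(F)C[C@H]1C(O[Si](C)(C)C)(c1cc(cc(c1)C(F)(F)F)C(F)(F)F)c1cc(cc(c1)C(F)(F)F)C(F)(F)F | intermediate
9 | (1R,2R,5S)-5-(dimethoxymethyl)-2-hydroxy-5-methyl-2-(propan-2-yl)cyclopentane-1-carbaldehyde | COC(OC)[C@@]1(C)CC[C@@](O)(C(C)C)[C@@H]1C=O | intermediate
10 | (1R,2S,3S)-3-(dimethoxymethyl)-2-[(1S)-1-hydroxy-3-methylbut-3-en-1-yl]-3-methyl-1-(propan-2-yl)cyclopentan-1-ol | COC(OC)[C@@]1(C)CC[C@@](O)(C(C)C)[C@@H]1[C@@H](O)CC(C)=C | intermediate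
11 | (1S,2S,3R)-3-hydroxy-2-[(1S)-1-hydroxy-3-methylbut-3-en-1-yl]-1-methyl-3-(propan-2-yl)cyclopentane-1-carbaldehyde | O=C[C@@]1(C)CC[C@@](O)(C(C)C)[C@@H]1[C@@H](O)CC(C)=C | intermediate
12 | (1R,2S,3S)-2-[(1S)-1-hydroxy-3-methylbut-3-en-1-yl]-3-(1-hydroxyprop-2-en-1-yl)-3-methyl-1-(propan-2-yl)cyclopentan-1-ol (both epimers at the prop-2-enyl carbinol carbon) | C=CC(O)[C@@]1(C)CC[C@@](O)(C(C)C)[C@@H]1[C@@H](O)CC(C)=C | intermediate
13 | (3R,3aS,4S,8aS)-6,8a-dimethyl-3-(propan-2-yl)-1,2,3,3a,4,5,8,8a-octahydroazulene-3,4,8-triol (both C8 epimers) | O[C@H]1CC(C)=CC(O)[C@@]2(C)CC[C@@](O)(C(C)C)[C@H]12 | intermediate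
14 | (3R,3aS,4S,8aS)-3,4-dihydroxy-6,8a-dimethyl-3-(propan-2-yl)-2,3,3a,4,5,8a-hexahydroazulen-8(1H)-one | O[C@H]1CC(C)=CC(=O)[C@@]2(C)CC[C@@](O)(C(C)C)[C@H]12 | intermediate
15 | 3,4,5-trimethoxybenzoyl chloride | COc1cc(C(Cl)=O)cc(OC)c1OC | starting material
16 | (3R,3aS,4S,8aS)-3-hydroxy-6,8a-dimethyl-8-oxo-3-(propan-2-yl)-1,2,3,3a,4,5,8,8a-octahydroazulen-4-yl 3,4,5-trimethoxybenzoate | COc1cc(C(=O)O[C@H]2CC(C)=CC(=O)[C@@]3(C)CC[C@@](O)(C(C)C)[C@H]23)cc(OC)c1OC | target

**Step count and risks**

Total step count: 11. Longest linear sequence: 10 steps (steps 1–3 and 5–11; step 4 is a one-step branch).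

Steps most likely to fail:

1. **Step 5** (Proposed new method). The aliphatic iminium ion may absorb too weakly for efficient electron transfer. E/Z isomerisation in the excited state or at the enaminyl radical may erode the diastereoselectivity. The acid co-catalyst may dehydrate the aldol or partly cleave the acetal. The fallback sets out from 4 and 6 and comes back at 10, using known thermal reactions in the racemic series. Compound 6 is converted with Et2Zn into its zinc homoenolate, which adds to 4 under CuBr·SMe2/Me3SiCl (conjugate addition of a zinc homoenolate) to give, after mild acidic work-up, racemic 3-(dimethoxymethyl)-3,7-dimethyl-6-oxooctanal F1. Pyrrolidine/AcOH then closes the ring by a 5-enolexo aldol addition to the racemate of 9, that is 9 together with its mirror image (1S,2S,5R)-5-(dimethoxymethyl)-2-hydroxy-5-methyl-2-(propan-2-yl)cyclopentane-1-carbaldehyde F2. Reagent-controlled allylboration with (−)-B-(2-methylallyl)diisopinocampheylborane, Ipc2B-CH2C(CH3)=CH2 (Et2O, −78 °C, then NaOH/H2O2) would convert the two enantiomers into 10 and the diastereomer (1S,2R,3R)-3-(dimethoxymethyl)-2-[(1S)-1-hydroxy-3-methylbut-3-en-1-yl]-3-methyl-1-(propan-2-yl)cyclopentan-1-ol F3. These are separated by chromatography, and the route continues from 10 at step 7.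

2. **Step 9.** Closure of the trans-fused seven-membered ring onto the 1,1-disubstituted alkene may be slow, so that oligomerisation or isomerisation of the allylic alcohol competes. The fallback sets out from 10 and comes back at 16, closing the ring at C7–C8 instead of C6=C7. Compound 10 is acylated with 15 (Et3N, DMAP) at the secondary hydroxyl to (1S)-1-[(1S,2R,5S)-5-(dimethoxymethyl)-2-hydroxy-5-methyl-2-(propan-2-yl)cyclopentyl]-3-methylbut-3-en-1-yl 3,4,5-trimethoxybenzoate F4. Acetal hydrolysis as in step 7 gives (1S)-1-[(1S,2R,5S)-5-formyl-2-hydroxy-5-methyl-2-(propan-2-yl)cyclopentyl]-3-methylbut-3-en-1-yl 3,4,5-trimethoxybenzoate F5. Me2AlCl (CH2Cl2, −78 → 0 °C) then promotes the intramolecular carbonyl-ene reaction between the aldehyde and the 2-methylallyl group to (3R,3aS,4S,8aS)-3,8-dihydroxy-8a-methyl-6-methylidene-3-(propan-2-yl)decahydroazulen-4-yl 3,4,5-trimethoxybenzoate F6. Dess–Martin oxidation gives (3R,3aS,4S,8aS)-3-hydroxy-8a-methyl-6-methylidene-8-oxo-3-(propan-2-yl)decahydroazulen-4-yl 3,4,5-trimethoxybenzoate F7, and RhCl3·3H2O (EtOH, 60 °C) moves the double bond into conjugation to give 16.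

3. **Step 6.** The chelate may not form fast enough in the aqueous medium, giving poor facial selectivity at the new carbinol carbon, and the acetal may be partly lost. The fallback sets out from 9 and comes back at 10. Substrate control is replaced by reagent control: (−)-B-(2-methylallyl)diisopinocampheylborane, Ipc2B-CH2C(CH3)=CH2, in Et2O at −78 °C, then NaOH/H2O2, delivers the 2-methylallyl group to the aldehyde face that gives the S carbinol under anhydrous, non-acidic conditions. This fallback passes through no new compound (F0).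

**Further compounds**

F1 | step 5 | 3-(dimethoxymethyl)-3,7-dimethyl-6-oxooctanal (racemic) | CC(C)C(=O)CCC(C)(CC=O)C(OC)OC
F2 | step 5 | (1S,2S,5R)-5-(dimethoxymethyl)-2-hydroxy-5-methyl-2-(propan-2-yl)cyclopentane-1-carbaldehyde | COC(OC)[C@]1(C)CC[C@](O)(C(C)C)[C@H]1C=O
F3 | step 5 | (1S,2R,3R)-3-(dimethoxymethyl)-2-[(1S)-1-hydroxy-3-methylbut-3-en-1-yl]-3-methyl-1-(propan-2-yl)cyclopentan-1-ol | COC(OC)[C@]1(C)CC[C@](O)(C(C)C)[C@H]1[C@@H](O)CC(C)=C
F4 | step 9 | (1S)-1-[(1S,2R,5S)-5-(dimethoxymethyl)-2-hydroxy-5-methyl-2-(propan-2-yl)cyclopentyl]-3-methylbut-3-en-1-yl 3,4,5-trimethoxybenzoate | COC(OC)[C@@]1(C)CC[C@@](O)(C(C)C)[C@@H]1[C@H](CC(C)=C)OC(=O)c1cc(OC)c(OC)c(OC)c1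
F5 | step 9 | (1S)-1-[(1S,2R,5S)-5-formyl-2-hydroxy-5-methyl-2-(propan-2-yl)cyclopentyl]-3-methylbut-3-en-1-yl 3,4,5-trimethoxybenzoate | O=C[C@@]1(C)CC[C@@](O)(C(C)C)[C@@H]1[C@H](CC(C)=C)OC(=O)c1cc(OC)c(OC)c(OC)c1
F6 | step 9 | (3R,3aS,4S,8aS)-3,8-dihydroxy-8a-methyl-6-methylidene-3-(propan-2-yl)decahydroazulen-4-yl 3,4,5-trimethoxybenzoate (both C8 epimers) | COc1cc(C(=O)O[C@H]2CC(=C)CC(O)[C@@]3(C)CC[C@@](O)(C(C)C)[C@H]23)cc(OC)c1OC
F7 | step 9 | (3R,3aS,4S,8aS)-3-hydroxy-8a-methyl-6-methylidene-8-oxo-3-(propan-2-yl)decahydroazulen-4-yl 3,4,5-trimethoxybenzoate | COc1cc(C(=O)O[C@H]2CC(=C)CC(=O)[C@@]3(C)CC[C@@](O)(C(C)C)[C@H]23)cc(OC)c1OC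
F0 | step 6 | none | none
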